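Germacrane numbering throughout: C1 ketone, C2=C3, ether O bridging C3 and C10, Z C4=C5 (Me C15), C6 ester carbinol, C7/C8 lactone fusion, C9, C10 (Me C14), C11=C13, C12 lactone carbonyl.
Retrosynthesis cuts, in this order: the ester C–O bond at C6; the furanone bond O–C3; the ring bond C1–C2; the bond C6–C7; the pair C7–C8 / O8–C12 that makes the lactone.
Enabling feature: the 3(2H)-furanone O–C3=C2–C1(=O)–C10 is what a C10 hydroxyl leaves when it adds 5-endo to a C1-keto C2≡C3 alkyne; that rod-like alkyne and the Z C4=C5 bond let the ten-membered carbocycle C1–C10 be closed before the oxygen bridge exists.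
Forward: the methylene lactone is built on C8 of a citramalate-derived alcohol, turned into a bromomethyl butenolide and joined to the Z-enynal at C6–C7; the carbocycle closes at C1–C2; oxidation gives the ynone; gold closes the furanone; the side-chain acid is attached last.
Stereochemistry: C10 from (R)-citramalic acid; C8 from the chiral iridium catalyst; C7 and C6 relayed from C8 in the Barbier step; 4Z from the commercial enynol; the side-chain carbinol from methyl (R)-3-hydroxybutanoate.

Key step: step 13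

Assumption: the ligand antipode in step 3 is the one that delivers the 5R lactone 7 (the sense is fixed in a first run and the other antipode is taken if needed); compounds 1, 4, 9 and 22 are bought.

Step 1
Reactants: 1 (R)-citramalic acid
Product: 2 (2R)-2-methylbutane-1,2,4-triol
Conditions: BH3·SMe2, B(OMe)3, THF, 0 °C to rt; MeOH quench
Reagents that add atoms: none
Why: Borane reduction of both carboxyl groups to primary alcohols leaves the tertiary carbinol C10 untouched, so the R configuration of the chiral pool is carried over.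

Step 2
Reactants: 2 (2R)-2-methylbutane-1,2,4-triol
Product: 3 2-[(4R)-2,2,4-trimethyl-1,3-dioxolan-4-yl]ethan-1-ol
Conditions: 2,2-dimethoxypropane, TsOH·H2O (cat.), acetone, rt
Reagents that add atoms: 2,2-dimethoxypropane, COC(C)(C)OC
Why: Acid-catalysed acetonide formation under thermodynamic control prefers the five-membered dioxolane of the 1,2-diol (C1 and C10 oxygens) over the six-membered dioxane, which leaves only the C8 hydroxyl free.

Step 3
Reactants: 3 2-[(4R)-2,2,4-trimethyl-1,3-dioxolan-4-yl]ethan-1-ol; 4 methyl 2-(acetoxymethyl)prop-2-enoate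
Product: 7 (5R)-3-methylidene-5-{[(4R)-2,2,4-trimethyl-1,3-dioxolan-4-yl]methyl}oxolan-2-one, via aldehyde 5 (not isolated), via hydroxy ester 6 (not isolated)
Conditions: [Ir(cod)Cl]2 (2.5 mol%), (R)-SEGPHOS (5 mol%), 4-cyano-3-nitrobenzoic acid (10 mol%), Cs2CO3 (20 mol%), THF, 60 °C
Reagents that add atoms: none
Why: Iridium-catalysed transfer-hydrogenative 2-(alkoxycarbonyl)allylation (Krische allylation) from the alcohol oxidation level: the cyclometalated iridium complex takes 3 to aldehyde 5, adds the ester-bearing allyl unit through a closed transition state whose aldehyde face (new centre C8) is set by the chiral bisphosphine, and hydroxy ester 6 lactonises in the flask.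

Step 4
Reactants: 7 (5R)-3-methylidene-5-{[(4R)-2,2,4-trimethyl-1,3-dioxolan-4-yl]methyl}oxolan-2-one
Product: 8 (5S)-3-(bromomethyl)-5-{[(4R)-2,2,4-trimethyl-1,3-dioxolan-4-yl]methyl}furan-2(5H)-one
Conditions: NBS (1.05 equiv), AIBN (cat.), PhCF3, 80 °C
Reagents that add atoms: N-bromosuccinimide, O=C1CCC(=O)N1Br
Why: Wohl–Ziegler bromination: hydrogen abstraction at the allylic ring methylene C7 gives a delocalised radical that takes up bromine at the exocyclic terminus C13, so the double bond moves into the ring and into conjugation while C8 is not involved and keeps its configuration (the descriptor changes from R to S only because C7 becomes sp2).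

Step 5
Reactants: 9 (Z)-3-methylpent-2-en-4-yn-1-ol
Product: 10 (Z)-3-methylpent-2-en-4-ynal
Conditions: MnO2, CH2Cl2, 0 °C to rt, dark; filtered solution used at once
Reagents that add atoms: none
Why: Manganese dioxide oxidation of a primary allylic alcohol stops at the aldehyde under neutral conditions, which should preserve the Z geometry of the C4=C5 bond.

Step 6
Reactants: 8 (5S)-3-(bromomethyl)-5-{[(4R)-2,2,4-trimethyl-1,3-dioxolan-4-yl]methyl}furan-2(5H)-one; 10 (Z)-3-methylpent-2-en-4-ynal
Product: 12 (4S,5S)-4-[(1R,2Z)-1-hydroxy-3-methylpent-2-en-4-yn-1-yl]-3-methylidene-5-{[(4R)-2,2,4-trimethyl-1,3-dioxolan-4-yl]methyl}oxolan-2-one, via allylzinc bromide 11 (not isolated)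
Conditions: Zn dust, THF/sat. aq. NH4Cl (2:1), 0 °C to rt
Reagents that add atoms: none
Why: Barbier allylation: allylzinc 11 reacts at its ring terminus C7 through a six-membered Zimmerman–Traxler transition state on the lactone face away from the C8 side chain (C7 trans to C8), and because the ring locks the allyl unit in the E-crotyl-like geometry and the alkenyl group of the aldehyde lies equatorial the carbinol C6 forms in the anti sense, which is the all-syn C6/C7/C8 array of the target, while the exocyclic methylene returns to C11.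

Step 7
Reactants: 12 (4S,5S)-4-[(1R,2Z)-1-hydroxy-3-methylpent-2-en-4-yn-1-yl]-3-methylidene-5-{[(4R)-2,2,4-trimethyl-1,3-dioxolan-4-yl]methyl}oxolan-2-one
Product: 13 (4S,5S)-5-[(2R)-2,3-dihydroxy-2-methylpropyl]-4-[(1R,2Z)-1-hydroxy-3-methylpent-2-en-4-yn-1-yl]-3-methylideneoxolan-2-one
Conditions: AcOH/H2O/THF (3:1:1), 40 °C
Reagents that add atoms: none
Why: Mild acid hydrolysis of the isopropylidene ketal frees the C1/C10 diol without touching the lactone, the enyne or the allylic C6 carbinol.

Step 8
Reactants: 13 (4S,5S)-5-[(2R)-2,3-dihydroxy-2-methylpropyl]-4-[(1R,2Z)-1-hydroxy-3-methylpent-2-en-4-yn-1-yl]-3-methylideneoxolan-2-one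
Product: 14 (4R,5S)-5-[(2R)-2-hydroxy-2-methyl-3-(triethylsilyloxy)propyl]-3-methylidene-4-[(1R,2Z)-3-methyl-1-(triethylsilyloxy)pent-2-en-4-yn-1-yl]oxolan-2-one
Conditions: TESCl (2.3 equiv), imidazole, DMF, 0 °C
Reagents that add atoms: chlorotriethylsilane, CC[Si](Cl)(CC)CC
Why: Silyl ether formation with TESCl and imidazole takes the primary C1 and the secondary C6 hydroxyl and leaves the hindered tertiary C10 hydroxyl free, which is the pattern the later steps need.

Step 9
Reactants: 14 (4R,5S)-5-[(2R)-2-hydroxy-2-methyl-3-(triethylsilyloxy)propyl]-3-methylidene-4-[(1R,2Z)-3-methyl-1-(triethylsilyloxy)pent-2-en-4-yn-1-yl]oxolan-2-one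
Product: 15 (4R,5S)-5-[(2R)-2-hydroxy-2-methyl-3-(triethylsilyloxy)propyl]-4-[(1R,2Z)-5-iodo-3-methyl-1-(triethylsilyloxy)pent-2-en-4-yn-1-yl]-3-methylideneoxolan-2-one
Conditions: NIS, AgNO3 (10 mol%), acetone, rt, dark
Reagents that add atoms: N-iodosuccinimide, O=C1CCC(=O)N1I
Why: Silver-catalysed electrophilic iodination of the terminal alkyne C–H gives the 1-iodoalkyne at C2 under neutral conditions that spare the silyl ethers, the free tertiary hydroxyl and the methylene lactone.

Step 10
Reactants: 15 (4R,5S)-5-[(2R)-2-hydroxy-2-methyl-3-(triethylsilyloxy)propyl]-4-[(1R,2Z)-5-iodo-3-methyl-1-(triethylsilyloxy)pent-2-en-4-yn-1-yl]-3-methylideneoxolan-2-one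
Product: 16 (2R)-2-hydroxy-3-{(2S,3R)-3-[(1R,2Z)-5-iodo-3-methyl-1-(triethylsilyloxy)pent-2-en-4-yn-1-yl]-4-methylidene-5-oxooxolan-2-yl}-2-methylpropanal
Conditions: (COCl)2, DMSO, CH2Cl2, −78 to −40 °C; Et3N, −78 to 0 °C; crude aldehyde used at once
Reagents that add atoms: none
Why: Swern oxidation applied directly to the bis-silyl ether: the activated sulfoxide cleaves the unhindered primary triethylsilyl ether and oxidises C1 to the aldehyde in one operation, while the secondary C6 silyl ether and the non-oxidisable tertiary C10 hydroxyl remain.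

Step 11
Reactants: 16 (2R)-2-hydroxy-3-{(2S,3R)-3-[(1R,2Z)-5-iodo-3-methyl-1-(triethylsilyloxy)pent-2-en-4-yn-1-yl]-4-methylidene-5-oxooxolan-2-yl}-2-methylpropanal
Product: 18 (4Z,6R,7R,8S,10R)-1,10-dihydroxy-6-(triethylsilyloxy)germacra-4,11(13)-dien-2-yn-12,8-olide (both C1 epimers), via alkynylchromium dichloride 17 (not isolated)
Conditions: CrCl2 (10 equiv), NiCl2 (cat.), THF, rt, slow addition of 16 to 2 mM
Reagents that add atoms: none
Why: Intramolecular Nozaki–Hiyama–Kishi alkynylation: the iodoalkyne is converted into alkynylchromium 17, which adds chemoselectively to the non-enolisable C1 aldehyde at high dilution and forms the C1–C2 bond of the ten-membered ring, the Z alkene bringing the two ends together and the linear C2≡C3 unit fitting the ring with little bending; the C1 configuration does not matter because C1 is oxidised next.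

Step 12
Reactants: 18 (4Z,6R,7R,8S,10R)-1,10-dihydroxy-6-(triethylsilyloxy)germacra-4,11(13)-dien-2-yn-12,8-olide (both C1 epimers)
Product: 19 (4Z,6R,7R,8S,10R)-10-hydroxy-1-oxo-6-(triethylsilyloxy)germacra-4,11(13)-dien-2-yn-12,8-olide
Conditions: Dess–Martin periodinane, CH2Cl2, 0 °C to rt
Reagents that add atoms: none
Why: Dess–Martin oxidation converts the secondary propargylic alcohol into the ynone, cannot oxidise the tertiary C10 hydroxyl, and takes both C1 epimers to one ketone.

Step 13
Reactants: 19 (4Z,6R,7R,8S,10R)-10-hydroxy-1-oxo-6-(triethylsilyloxy)germacra-4,11(13)-dien-2-yn-12,8-olide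
Product: 20 (4Z,6R,7R,8S,10R)-3,10-epoxy-1-oxo-6-(triethylsilyloxy)germacra-2,4,11(13)-trien-12,8-olide
Conditions: (Ph3P)AuNTf2 (5 mol%), CH2Cl2, rt
Reagents that add atoms: none
Why: The cationic gold complex binds the C2≡C3 bond of 19, which the C1 ketone polarises toward C3, the C10 hydroxyl lying across the ring adds to C3 anti to the metal, and protodeauration at C2 releases the catalyst and the vinylogous ester 20. The closest known reaction is the gold- or amine-promoted cyclisation of α′-hydroxy ynones to 3(2H)-furanones, used here in a transannular setting. The five-membered ring O–C10–C1–C2=C3 closes in the 5-endo-dig mode, which turns the ten-membered carbocycle into the oxygen-bridged bicycle and releases the bending strain of the ring alkyne. No stereocentre is formed: C6, C7, C8 and C10 are spectators and the 4Z geometry is held by the ring. The selectivity needed is regio- and chemoselectivity, attack of O10 at C3 and not at C2 (a 4-exo closure is not accessible) and not by an outside nucleophile on the ynone or the methylene lactone, and it rests on the proximity of O10 to C3, on the silyl cap at C6 that leaves no second hydroxyl, and on the neutral, non-nucleophilic medium.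

Step 14
Reactants: 20 (4Z,6R,7R,8S,10R)-3,10-epoxy-1-oxo-6-(triethylsilyloxy)germacra-2,4,11(13)-trien-12,8-olide
Product: 21 (4Z,6R,7S,8S,10R)-3,10-epoxy-6-hydroxy-1-oxogermacra-2,4,11(13)-trien-12,8-olide
Conditions: HF·pyridine, pyridine, THF, 0 °C
Reagents that add atoms: none
Why: Buffered fluoride cleavage of the secondary triethylsilyl ether leaves the vinylogous ester, the methylene lactone and all stereocentres untouched (the C7 descriptor changes to S only through the priority change at O6).

Step 15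
Reactants: 22 methyl (3R)-3-hydroxybutanoate
Product: 23 methyl (3R)-3-(triethylsilyloxy)butanoate
Conditions: TESCl, imidazole, CH2Cl2, 0 °C to rt
Reagents that add atoms: chlorotriethylsilane, CC[Si](Cl)(CC)CC
Why: Standard silyl ether formation protects the carbinol, whose R configuration comes from the chiral pool and is not touched here or later.

Step 16
Reactants: 23 methyl (3R)-3-(triethylsilyloxy)butanoate
Product: 24 (3R)-3-(triethylsilyloxy)butanal
Conditions: i-Bu2AlH (1.05 equiv), CH2Cl2, −78 °C; aq. potassium sodium tartrate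
Reagents that add atoms: none
Why: Partial reduction of the methyl ester with diisobutylaluminium hydride at −78 °C stops at the aldehyde oxidation level, a standard outcome for β-silyloxy esters.

Step 17
Reactants: 24 (3R)-3-(triethylsilyloxy)butanal
Product: 26 (3R)-2-methylidene-3-(triethylsilyloxy)butanal, via Mannich base 25 (not isolated)
Conditions: Eschenmoser's salt (2 equiv), Et3N, CH2Cl2, rt
Reagents that add atoms: N,N-dimethylmethylideneammonium iodide (Eschenmoser's salt), C=[N+](C)C.[I-]
Why: Mannich α-methylenation: the aldehyde reacts at C2 with the iminium salt to give Mannich base 25, which loses dimethylamine under the basic conditions and leaves the 2-methylidene aldehyde, while the silyloxy-bearing C3 is not enolisable and keeps its configuration.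

Step 18
Reactants: 26 (3R)-2-methylidene-3-(triethylsilyloxy)butanal
Product: 27 (3R)-2-methylidene-3-(triethylsilyloxy)butanoic acid
Conditions: NaClO2, NaH2PO4, 2-methylbut-2-ene, t-BuOH/H2O, 0 °C to rt
Reagents that add atoms: sodium chlorite, [Na+].[O-]Cl=O
Why: Pinnick oxidation turns the enal into the acrylic acid without touching the electron-poor double bond or the silyl ether, the alkene scavenger taking up the hypochlorous acid.

Step 19
Reactants: 21 (4Z,6R,7S,8S,10R)-3,10-epoxy-6-hydroxy-1-oxogermacra-2,4,11(13)-trien-12,8-olide; 27 (3R)-2-methylidene-3-(triethylsilyloxy)butanoic acid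
Product: 29 (4Z,6R,7R,8S,10R)-3,10-epoxy-1-oxo-6-{[(3R)-2-methylidene-3-(triethylsilyloxy)butanoyl]oxy}germacra-2,4,11(13)-trien-12,8-olide, via mixed anhydride 28 (not isolated)
Conditions: 27, 2,4,6-trichlorobenzoyl chloride, Et3N, toluene, rt; then 21, DMAP, 0 °C to rt
Reagents that add atoms: none
Why: Yamaguchi esterification: mixed anhydride 28 is opened at the less hindered acrylic carbonyl and the acyl group is passed to the secondary C6 hydroxyl, which is acylated with retention since no bond to C6 is broken.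

Step 20
Reactants: 29 (4Z,6R,7R,8S,10R)-3,10-epoxy-1-oxo-6-{[(3R)-2-methylidene-3-(triethylsilyloxy)butanoyl]oxy}germacra-2,4,11(13)-trien-12,8-olide
Product: 30 (4Z,6R,7R,8S,10R)-3,10-epoxy-6-{[(3R)-3-hydroxy-2-methylidenebutanoyl]oxy}-1-oxogermacra-2,4,11(13)-trien-12,8-olide (CNP0266753.1)
Conditions: HF·pyridine, THF, 0 °C to rt
Reagents that add atoms: none
Why: Acidic fluoride desilylation frees the side-chain carbinol without base, so neither the acrylate nor the methylene lactone should suffer conjugate addition and the ester should not migrate.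

Compound list
1 | (R)-citramalic acid, (2R)-2-hydroxy-2-methylbutanedioic acid | C[C@@](O)(CC(=O)O)C(=O)O | starting material
2 | (2R)-2-methylbutane-1,2,4-triol | C[C@@](O)(CCO)CO | intermediate
3 | 2-[(4R)-2,2,4-trimethyl-1,3-dioxolan-4-yl]ethan-1-ol | C[C@@]1(CCO)COC(C)(C)O1 | intermediate
4 | methyl 2-(acetoxymethyl)prop-2-enoate | C=C(COC(C)=O)C(=O)OC | starting material
5 | 2-[(4R)-2,2,4-trimethyl-1,3-dioxolan-4-yl]acetaldehyde | C[C@@]1(CC=O)COC(C)(C)O1 | intermediate
6 | methyl (4R)-4-hydroxy-2-methylidene-5-[(4R)-2,2,4-trimethyl-1,3-dioxolan-4-yl]pentanoate | C=C(C[C@@H](O)C[C@]1(C)COC(C)(C)O1)C(=O)OC | intermediate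
7 | (5R)-3-methylidene-5-{[(4R)-2,2,4-trimethyl-1,3-dioxolan-4-yl]methyl}oxolan-2-one | C=C1C[C@H](C[C@]2(C)COC(C)(C)O2)OC1=O | intermediate
8 | (5S)-3-(bromomethyl)-5-{[(4R)-2,2,4-trimethyl-1,3-dioxolan-4-yl]methyl}furan-2(5H)-one | BrCC1=C[C@H](C[C@]2(C)COC(C)(C)O2)OC1=O | intermediate
9 | (Z)-3-methylpent-2-en-4-yn-1-ol | C#C/C(C)=C\CO | starting material
10 | (Z)-3-methylpent-2-en-4-ynal | C#C/C(C)=C\C=O | intermediate
11 | {[(5S)-2-oxo-5-{[(4R)-2,2,4-trimethyl-1,3-dioxolan-4-yl]methyl}-2,5-dihydrofuran-3-yl]methyl}zinc bromide | Br[Zn]CC1=C[C@H](C[C@]2(C)COC(C)(C)O2)OC1=O | intermediate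
12 | (4S,5S)-4-[(1R,2Z)-1-hydroxy-3-methylpent-2-en-4-yn-1-yl]-3-methylidene-5-{[(4R)-2,2,4-trimethyl-1,3-dioxolan-4-yl]methyl}oxolan-2-one | C=C1C(=O)O[C@@H](C[C@]2(C)COC(C)(C)O2)[C@@H]1[C@H](O)/C=C(C)\C#C | intermediate
13 | (4S,5S)-5-[(2R)-2,3-dihydroxy-2-methylpropyl]-4-[(1R,2Z)-1-hydroxy-3-methylpent-2-en-4-yn-1-yl]-3-methylideneoxolan-2-one | C=C1C(=O)O[C@@H](C[C@@](C)(O)CO)[C@@H]1[C@H](O)/C=C(C)\C#C | intermediate
14 | (4R,5S)-5-[(2R)-2-hydroxy-2-methyl-3-(triethylsilyloxy)propyl]-3-methylidene-4-[(1R,2Z)-3-methyl-1-(triethylsilyloxy)pent-2-en-4-yn-1-yl]oxolan-2-one | C=C1C(=O)O[C@@H](C[C@@](C)(O)CO[Si](CC)(CC)CC)[C@@H]1[C@H](O[Si](CC)(CC)CC)/C=C(C)\C#C | intermediate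
15 | (4R,5S)-5-[(2R)-2-hydroxy-2-methyl-3-(triethylsilyloxy)propyl]-4-[(1R,2Z)-5-iodo-3-methyl-1-(triethylsilyloxy)pent-2-en-4-yn-1-yl]-3-methylideneoxolan-2-one | C=C1C(=O)O[C@@H](C[C@@](C)(O)CO[Si](CC)(CC)CC)[C@@H]1[C@H](O[Si](CC)(CC)CC)/C=C(C)\C#CI | intermediate
16 | (2R)-2-hydroxy-3-{(2S,3R)-3-[(1R,2Z)-5-iodo-3-methyl-1-(triethylsilyloxy)pent-2-en-4-yn-1-yl]-4-methylidene-5-oxooxolan-2-yl}-2-methylpropanal | C=C1C(=O)O[C@@H](C[C@@](C)(O)C=O)[C@@H]1[C@H](O[Si](CC)(CC)CC)/C=C(C)\C#CI | intermediate
17 | alkynylchromium dichloride of 16 (CrCl2 in place of iodine at C2) | C=C1C(=O)O[C@@H](C[C@@](C)(O)C=O)[C@@H]1[C@H](O[Si](CC)(CC)CC)/C=C(C)\C#C[Cr](Cl)Cl | intermediate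
18 | (4Z,6R,7R,8S,10R)-1,10-dihydroxy-6-(triethylsilyloxy)germacra-4,11(13)-dien-2-yn-12,8-olide (both C1 epimers) | C=C1C(=O)O[C@H]2C[C@@](C)(O)C(O)C#C/C(C)=C\[C@@H](O[Si](CC)(CC)CC)[C@H]12 | intermediate
19 | (4Z,6R,7R,8S,10R)-10-hydroxy-1-oxo-6-(triethylsilyloxy)germacra-4,11(13)-dien-2-yn-12,8-olide | C=C1C(=O)O[C@H]2C[C@@](C)(O)C(=O)C#C/C(C)=C\[C@@H](O[Si](CC)(CC)CC)[C@H]12 | intermediate
20 | (4Z,6R,7R,8S,10R)-3,10-epoxy-1-oxo-6-(triethylsilyloxy)germacra-2,4,11(13)-trien-12,8-olide | C=C1C(=O)O[C@H]2C[C@@]3(C)OC(=CC3=O)/C(C)=C\[C@@H](O[Si](CC)(CC)CC)[C@H]12 | intermediate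
21 | (4Z,6R,7S,8S,10R)-3,10-epoxy-6-hydroxy-1-oxogermacra-2,4,11(13)-trien-12,8-olide | C=C1C(=O)O[C@H]2C[C@@]3(C)OC(=CC3=O)/C(C)=C\[C@@H](O)[C@H]12 | intermediate
22 | methyl (3R)-3-hydroxybutanoate | C[C@@H](O)CC(=O)OC | starting material
23 | methyl (3R)-3-(triethylsilyloxy)butanoate | C[C@@H](O[Si](CC)(CC)CC)CC(=O)OC | intermediate
24 | (3R)-3-(triethylsilyloxy)butanal | C[C@@H](O[Si](CC)(CC)CC)CC=O | intermediate
25 | (3R)-2-[(dimethylamino)methyl]-3-(triethylsilyloxy)butanal (C2 epimers) | C[C@@H](O[Si](CC)(CC)CC)C(CN(C)C)C=O | intermediate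
26 | (3R)-2-methylidene-3-(triethylsilyloxy)butanal | C[C@@H](O[Si](CC)(CC)CC)C(=C)C=O | intermediate
27 | (3R)-2-methylidene-3-(triethylsilyloxy)butanoic acid | C[C@@H](O[Si](CC)(CC)CC)C(=C)C(=O)O | intermediate
28 | (3R)-2-methylidene-3-(triethylsilyloxy)butanoic 2,4,6-trichlorobenzoic anhydride | C[C@@H](O[Si](CC)(CC)CC)C(=C)C(=O)OC(=O)c1c(Cl)cc(Cl)cc1Cl | intermediate
29 | (4Z,6R,7R,8S,10R)-3,10-epoxy-1-oxo-6-{[(3R)-2-methylidene-3-(triethylsilyloxy)butanoyl]oxy}germacra-2,4,11(13)-trien-12,8-olide | C=C1C(=O)O[C@H]2C[C@@]3(C)OC(=CC3=O)/C(C)=C\[C@@H](OC(=O)C(=C)[C@@H](C)O[Si](CC)(CC)CC)[C@H]12 | intermediate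
30 | (4Z,6R,7R,8S,10R)-3,10-epoxy-6-{[(3R)-3-hydroxy-2-methylidenebutanoyl]oxy}-1-oxogermacra-2,4,11(13)-trien-12,8-olide | C=C1C(=O)O[C@H]2C[C@@]3(C)OC(=CC3=O)/C(C)=C\[C@@H](OC(=O)C(=C)[C@@H](C)O)[C@H]12 | target

Total step count: 20.
Longest linear sequence: 15 steps (steps 1–4, 6–14, 19 and 20, from compound 1).

Steps most likely to fail

Step 11 (ring closure). What may go wrong: intermolecular addition leading to oligomers, and decay of the free α-hydroxy aldehyde (self-condensation, α-ketol shift) under the Lewis-acidic chromium salts before the slow ring closure occurs. Fallback: the ring is closed on a masked aldehyde. Setting out from 15, the tertiary hydroxyl is capped with N-(trimethylsilyl)imidazole to give the C10 trimethylsilyl ether F1. The same oxidative desilylation under Swern conditions gives the α-silyloxy aldehyde F2, which should be monomeric and storable. CrCl2 with catalytic NiCl2 at high dilution then gives the macrocyclic carbinol F3, and Dess–Martin oxidation gives the silylated ynone F4. Brief treatment with AcOH/THF/H2O at 0 °C should remove the tertiary trimethylsilyl group, which sits next to the ketone and is far more labile than the secondary triethylsilyl ether, and the route is back at 19.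

Step 6 (Barbier coupling). What may go wrong: erosion of facial selectivity at the aldehyde carbon C6 if the zinc reagent reacts through an open or boat arrangement, Z to E drift of the enal in the aqueous ammonium chloride, and attack through the exocyclic terminus. Fallback: the coupling is moved from zinc to boron. Setting out from 8, borylation (B2pin2, CuCl cat., KOAc, DMF, rt) gives the allylboronate F5, which is heated with 10 in toluene under anhydrous, neutral conditions. The boron-centred chair is closed and stereospecific for the ring-locked allyl geometry, and a non-oxidative work-up with triethanolamine releases 12.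

Step 4 (bromination). What may go wrong: over-bromination at C8 once the butenolide has formed (the C8 hydrogen is then allylic and next to oxygen), with loss of the C8 configuration, and radical attack on the ketal. Fallback: an ionic two-step sequence. Setting out from 7, bromine is added to the exocyclic alkene (Br2, CH2Cl2, 0 °C) to give the dibromide F6. Dehydrobromination with Et3N in Et2O at 0 °C removes the tertiary bromide together with a ring hydrogen at C7, so the conjugated endocyclic alkene forms and the route is back at 8.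

Further compounds
F1 | step 11 | (4R,5S)-4-[(1R,2Z)-5-iodo-3-methyl-1-(triethylsilyloxy)pent-2-en-4-yn-1-yl]-3-methylidene-5-[(2R)-2-methyl-3-(triethylsilyloxy)-2-(trimethylsilyloxy)propyl]oxolan-2-one | C=C1C(=O)O[C@@H](C[C@@](C)(O[Si](C)(C)C)CO[Si](CC)(CC)CC)[C@@H]1[C@H](O[Si](CC)(CC)CC)/C=C(C)\C#CI
F2 | step 11 | (2R)-3-{(2S,3R)-3-[(1R,2Z)-5-iodo-3-methyl-1-(triethylsilyloxy)pent-2-en-4-yn-1-yl]-4-methylidene-5-oxooxolan-2-yl}-2-methyl-2-(trimethylsilyloxy)propanal | C=C1C(=O)O[C@@H](C[C@@](C)(O[Si](C)(C)C)C=O)[C@@H]1[C@H](O[Si](CC)(CC)CC)/C=C(C)\C#CI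
F3 | step 11 | (4Z,6R,7R,8S,10R)-1-hydroxy-6-(triethylsilyloxy)-10-(trimethylsilyloxy)germacra-4,11(13)-dien-2-yn-12,8-olide (both C1 epimers) | C=C1C(=O)O[C@H]2C[C@@](C)(O[Si](C)(C)C)C(O)C#C/C(C)=C\[C@@H](O[Si](CC)(CC)CC)[C@H]12
F4 | step 11 | (4Z,6R,7R,8S,10R)-1-oxo-6-(triethylsilyloxy)-10-(trimethylsilyloxy)germacra-4,11(13)-dien-2-yn-12,8-olide | C=C1C(=O)O[C@H]2C[C@@](C)(O[Si](C)(C)C)C(=O)C#C/C(C)=C\[C@@H](O[Si](CC)(CC)CC)[C@H]12
F5 | step 6 | (5S)-3-[(4,4,5,5-tetramethyl-1,3,2-dioxaborolan-2-yl)methyl]-5-{[(4R)-2,2,4-trimethyl-1,3-dioxolan-4-yl]methyl}furan-2(5H)-one | CC1(C)OB(CC2=C[C@H](C[C@]3(C)COC(C)(C)O3)OC2=O)OC1(C)C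
F6 | step 4 | (5S)-3-bromo-3-(bromomethyl)-5-{[(4R)-2,2,4-trimethyl-1,3-dioxolan-4-yl]methyl}oxolan-2-one (C3 epimers) | BrCC1(Br)C[C@H](C[C@]2(C)COC(C)(C)O2)OC1=O
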